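Birch, alder and maple were the runs I had before the new flask, and from each I took the loss: the share of the E charged that was missing from X, averaged from the second reading on.

| setting | birch | alder | maple | flask |
|---|---|---|---|---|
| E | 0.10 M | 0.10 M | 0.050 M | 0.10 M |
| Q | 7.5 mM (in portions, 3) | 11 mM (in portions, 3) | 15 mM (in portions, 3) | 15 mM (in portions, 3) |
| remark | run made earlier; portions every 3.0 s | run made earlier; portions every 3.0 s | run made earlier; portions every 3.0 s | the portions of Q follow each other after 3.0 s, the first at the start |
| time |  |  |  | 25 min |

- birch (time / min: E / %, X / %): 2.50: 30, 61; 8.00: 1, 94; 12.0: 1, 92; 20.0: 0, 93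
- alder (time / min: E / %, X / %): 2.50: 10, 80; 8.00: 0, 94; 12.0: 0, 94; 20.0: 0, 94
- maple (time / min: E / %, X / %): 1.50: 3, 91; 4.00: 0, 100; 8.00: 2, 96; 20.0: 0, 96

(each reading ± 1.5 percentage points)

1. the state of affairs at 25 min: stopped, and by what, or still going (all of E has reacted / it is still moving / no working catalyst is left)
2. how much of the E has reacted by 25 min
3. how much X there is at 25 min, in percent of the E charged

- the numbers in the tables scatter with a standard deviation of 1.5 percentage points
- the reaction counts as stopped when no species that holds the E changes by six tenths of a point or more over the second half of the time

I went through the settings one at a time. By hand, more Q should speed the flask and might spare E. From birch to alder, with Q raised from 7.5 mM to 11 mM, E at 2.50 min did fall from 30 % to 10 %, but the loss moved from 7.00 % to 6.00 %, against a scatter of 1.5 percentage points. Less E should leave the lost share unchanged if each E ran its own risk, but maple, with half the E and also more Q than birch, lost 2.67 %, so, two settings differing there and the step in Q from birch to alder having moved the loss so little, I read the loss as following the E charged. Time should add nothing once E is used up, and birch held 1 % of E at 8.00 min, with X flat up to 20.0 min. The portions should not count, since the last went in at 6.00 s, much earlier than the first reading.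

I summed the losses and divided by the summed charges of E, which gave 0.627 M⁻¹; this toll, the lost share of the E charged per unit of E concentration charged, was the quantity I carried. The flask has twice birch's Q, so I expected E, the limiting reagent, to be used up well before 25 min, and 0.10 M of E at that toll costs 6.27 %, leaving X at 93.7 %.

The forecast, higher than my figure, said all of E has reacted, with conversion 100 % and X 95 % (from 92.5 % to 97 %), holding that “The loss seems to depend mainly on E concentration”.

The flask gave all of E has reacted, with conversion 100 % and X 93.9 %.

    D → Q + X (k = 0.530 s⁻¹)
    Z → D (k = 0.150 s⁻¹)
    E + D → J (k = 0.410 M⁻¹ s⁻¹)
    E + Q → Z (k = 3.70 M⁻¹ s⁻¹)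

The flask's missing 6.10 % stood against the 6.27 % from the toll. The toll is the loss of E + D to J: the flask run without that step reached 100 % of X instead of 93.9 %. The neighbour flask with 3.70 mM of Q kept 14 % of its E unreacted at 25.0 min, so taking the toll's 6.27 % of the E charged from the 86.0 % that reacted reckoned X at 79.7 %, and that neighbour held 79.6 %.

(The numbers in the tables are simulated with constants of no real substance, noise included.)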